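The data were generated by integration for substances that don't exist.

A small charge of free base is what we have to choose for the next run. In maple, at 0.024 M, 31.6 % of the electrophile is left at 0.500 d. In ash, at 0.053 M, 33.2 % is left at 0.208 d.

| setting | maple | ash | flask |
|---|---|---|---|
| electrophile | 0.050 M | 0.050 M | 0.050 M |
| nucleophile | 0.075 M | 0.075 M | 0.0750 M |
| free base | 0.024 M | 0.053 M |  |
| remark | run made earlier | run made earlier |  |
| time |  |  | 6.0 d |

- maple (time / d: product / %, electrophile / %): 0.500: 66.8, 31.6; 1.04: 74.0, 27.7; 1.67: 75.7, 24.9; 2.08: 76.7, 23.0; 2.50: 78.8, 22.2; 3.00: 79.0, 19.0; 4.00: 82.6, 16.1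
- ash (time / d: product / %, electrophile / %): 0.208: 66.1, 33.2; 0.500: 70.1, 31.1; 1.04: 73.9, 23.3; 1.67: 80.1, 20.6; 2.00: 81.8, 19.6; 3.00: 86.1, 15.2; 4.00: 91.5, 11.9

(standard deviation of a reading: 1 percentage point)

- the amount of free base is what is sought; it is there from the start
- the numbers in the tables scatter with a standard deviation of 1 percentage point

- the concentration of free base at which the part of the electrophile that has reacted at 6.0 d is just 90 %, in M

We work with the fraction of electrophile left, not the fraction made, and watch its logarithm. Between first and last reading, that logarithm falls by 0.193 /d in maple. In ash, with more free base, it falls faster, by 0.271 /d. Running the maple tail back to the start gives 34.8 % left after the early drop.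

The new flask must leave 10.0 % at 6.0 d, so if its early drop leaves the same as in maple, its tail must fall by 0.208 /d. We call this the needed tail rate: the logarithm of the fraction left after the early drop over the fraction wanted, divided by the time. It lies above maple and below ash, so we draw a straight line between the two runs. We would charge c(free base) = 0.0296 M, as a reading that carries the scatter of 1 point.

The forecast gives 0.031 M, slightly above ours, on this ground: “That lies between the two runs, so this is interpolation”. Our way takes two readings from each run.

The flask gives c(free base) = 0.0356 M.

    electrophile + nucleophile → acid set free + product (k = 0.290 /M/min)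
    nucleophile + acid set free ⇌ protonated nucleophile, settled at all times (K = 65000 /M)
    acid set free + free base ⇌ salt of the base (K = 2.60 × 10⁵ /M, k = 0.510 /M/min)
    free base ⇌ dormant form (K = 1.50, k = 5.90 × 10⁻⁴ /min)
    2 nucleophile → homo dimer (k = 0.0430 /M/min)

At that charge, 10.1 % of the charged free base is still free at 6.00 d. We put the needed tail rate to use on this flask. From 30.3 % left at 0.600 d down to 10.0 % at 6.0 d, this flask falls by 0.205 /d, close to 0.208 /d. At twice the dilution, the thin flask ends with 85.8 % reacted. Had its early drop also left 34.8 %, its tail would be 0.149 /d, slower than the needed 0.208 /d.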